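**Remark (assumption):** the stereocentre of the target is read as S (O > C12 > C14 > H). The ketoreductase of step 5 is taken from a screening panel of Prelog-selective enzymes, and its identity is fixed by that screen.

## Analysis of the target

Target 9 is (S)-13-hydroxy-1-(2,4,6-trihydroxyphenyl)hexadecan-1-one: a phloroglucinol ring (C1'–C6', hydroxyls on C2', C4', C6') C-acylated at C1' by an unbranched C16 chain, in which C1 is the aryl ketone, C2–C12 are eleven methylenes, C13 is a secondary carbinol and C14–C16 are an n-propyl end. The only stereocentre is C13, and it lies eleven methylenes from the nearest functional group, so nothing in the molecule can relay stereochemistry to it. The defining feature is that C13 carries two unbranched alkyl arms, the C14–C16 propyl group and the C12→C2 undecamethylene chain, which are identical over the first three atoms out from C13, so that a small chiral reductant that reads only the immediate surroundings of a C13 carbonyl cannot tell them apart. The two oxygenated chain carbons differ sharply in reactivity: the C1 carbonyl is a hydrogen-bonded vinylogous acid, inert to hydride, whereas a C13 carbonyl would be an ordinary dialkyl ketone. The acylphloroglucinol is acidic, electron-rich, prone to autoxidation in base and open to further C-acylation at C3'/C5'. A free C13 hydroxyl would be acylated or ionised under Friedel–Crafts conditions. The difficulty is therefore economy rather than any single bond: routes that fix C13 early pay for it with protection and redox adjustment, whereas the structure invites fixing C13 last, on an unprotected achiral precursor.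

## Retrosynthetic reasoning

**9 ⇒ 8 (C13–H bond).** The stereocentre is removed first, which reveals the achiral diketone 8. The forward step must reduce the C13 carbonyl only, from its re face, and leave the C1 carbonyl alone. An enzyme of the ketoreductase class is chosen because its binding pockets read the length of the two arms at C13, the one difference between them. The C1 carbonyl protects itself by its vinylogous-acid character. The gain is that every earlier compound is achiral and no protecting group is needed anywhere.

**8 ⇒ 6 + 7 (C1–C1' bond).** The aryl ketone is cut by a Friedel–Crafts disconnection into acid chloride 6 and the symmetric triphenol 7. All three free positions of 7 are equivalent, and the first acyl group deactivates the ring, so the forward reaction should stop at mono-acylation. Compound 6 comes from acid 5 by a routine functional group change. The forward reaction must tolerate a remote dialkyl ketone in the presence of a Lewis acid.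

**5 ⇒ 3 (reconnection of C1 to C12).** The acid carbon C1 and the carbon α to the ketone, C12, are reconnected to give the twelve-membered β-diketone 3. In the forward direction a retro-Claisen cleavage of the C1–C12 bond by aqueous alkali opens the ring. This releases the carboxylic acid at C1 and the ketone at C13 in one operation, with the correct eleven methylenes between them. The gain is that C1–C12 come from one commodity ring and no long α,ω-difunctional chain has to be differentiated at its two ends. The forward reaction must cleave on the ring side of the diketone.

**3 ⇒ 1 + 2 (C12–C13 bond).** The β-diketone is cut between the ring α-carbon and the exocyclic carbonyl, which gives ring ketone 1 and acid chloride 2. The forward reaction is a C-acylation of the enolate of 1 and must avoid O-acylation and double acylation.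

## Alternatives that were turned down

Alternative 1: the textbook route. The disconnections are C1–C1' by Friedel–Crafts acylation and C11–C12 by epoxide opening. Chiral-pool (S)-2-propyloxirane A1 would be opened at its CH2 under copper catalysis by undec-10-en-1-ylmagnesium bromide A2 to give (S)-hexadec-15-en-4-ol A3. O-Acetylation, hydroboration–oxidation and oxidation would give (S)-13-acetoxyhexadecanoic acid A4, followed by acid chloride formation, acylation of 7 and deacetylation. Every step from A1 and A2 through A3 to A4 is reliable, but C13 is in place before the Lewis-acidic ring acylation, so its hydroxyl must be protected and released. C1 also has to be taken through two oxidation-state changes. This is about seven steps, none doing more than one job.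

Alternative 2: disconnection at C12–C13 with stereoconvergence. A nickel-catalysed enantioconvergent Negishi coupling of racemic 2-(1-chlorobutyl)-4,4,5,5-tetramethyl-1,3,2-dioxaborolane A5 with (12-methoxy-12-oxododecyl)zinc bromide A6 would give methyl (S)-13-(4,4,5,5-tetramethyl-1,3,2-dioxaborolan-2-yl)hexadecanoate A7. Oxidation of the C–B bond with retention would follow. This is attractive because the catalyst that joins A5 and A6 distinguishes B, H and C at C13, not two n-alkyl arms. It was turned down on step economy. In A7 the C13 centre is created at the boron level and before the arene is attached, so C–B oxidation, ester hydrolysis, O-protection, ring acylation and deprotection must follow, giving eight to nine steps. The C–B oxidation cannot be postponed past ring acylation, because basic peroxide would attack the 2,4,6-trihydroxyaryl ketone in a Dakin-type oxidation.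

Alternative 3: disconnection at C13–O by late-stage enzymatic C–H hydroxylation. 1-(2,4,6-Trihydroxyphenyl)hexadecan-1-one A8 would be hydroxylated by a cytochrome P450 monooxygenase of the subterminal fatty-acid hydroxylase class. It was turned down because the C13, C14 and C15 methylenes of A8 differ only in their distance from the chain end. Hydroxylases of this class characteristically spread over the ω-1 to ω-3 positions, and neither the site nor the face can be fixed by design. The electron-rich triphenol of A8 is itself open to oxidation by the iron-oxo species, and regioisomeric alcohols of this kind would be hard to separate. In the chosen route the position of the oxygen is fixed by synthesis and the enzyme only has to choose a face.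

Key step: step 5

## Route

Step 1
Reactants: 1 cyclododecanone; 2 butanoyl chloride
Product: 3 2-butanoylcyclododecan-1-one (racemic at ring C2; this centre is removed in step 2)
Conditions: MgBr2·OEt2 (2.5 equiv), i-Pr2NEt (3 equiv), CH2Cl2, rt; 1 M HCl work-up
Reagents that add atoms: none
Why: Soft enolisation and C-acylation (crossed Claisen-type ketone acylation): Mg(II) coordination acidifies the α-C–H so that the amine base suffices, and the β-diketone is held as its magnesium chelate, which should suppress O-acylation and a second acylation; the new ring stereocentre is formed racemic and is irrelevant.

Step 2
Reactants: 3 2-butanoylcyclododecan-1-one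
Product: 5 13-oxohexadecanoic acid, via sodium 13-oxohexadecanoate 4 (not isolated)
Conditions: NaOH (3 equiv), H2O/EtOH, reflux; then aq HCl to pH 2
Reagents that add atoms: sodium hydroxide, [Na+].[OH-]
Why: Retro-Claisen cleavage of a 2-acylcycloalkanone: hydroxide adds to the ring carbonyl and the tetrahedral intermediate expels the enolate of the butanoyl ketone, which opens the ring to the C1 carboxylate and the C13 ketone. Attack at the exocyclic carbonyl would only return 1, which can be recycled.

Step 3
Reactants: 5 13-oxohexadecanoic acid
Product: 6 13-oxohexadecanoyl chloride (used crude after evaporation)
Conditions: (COCl)2 (1.3 equiv), DMF (cat.), CH2Cl2, 0 °C → rt; evaporate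
Reagents that add atoms: oxalyl chloride, ClC(=O)C(Cl)=O
Why: Vilsmeier-catalysed acid chloride formation; the remote unactivated dialkyl ketone should be inert at room temperature.

Step 4
Reactants: 6 13-oxohexadecanoyl chloride; 7 benzene-1,3,5-triol (phloroglucinol, anhydrous)
Product: 8 1-(2,4,6-trihydroxyphenyl)hexadecane-1,13-dione
Conditions: AlCl3 (4 equiv), CH2Cl2/MeNO2, 0 °C → rt; ice/1 M HCl
Reagents that add atoms: none
Why: Friedel–Crafts C-acylation: the three free positions of 7 are equivalent, the first acyl group deactivates the ring against a second, and any O-acyl ester should converge on the same ketone by Fries rearrangement. The extra AlCl3 complexes the C13 ketone.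

Step 5
Reactants: 8 1-(2,4,6-trihydroxyphenyl)hexadecane-1,13-dione
Product: 9 (S)-13-hydroxy-1-(2,4,6-trihydroxyphenyl)hexadecan-1-one
Conditions: Prelog-selective NADPH-dependent ketoreductase (alcohol dehydrogenase class, from panel screen), NADP+ (cat.), i-PrOH (15% v/v), KPi buffer pH 7.0, DMSO (10% v/v), 30 °C, N2
Reagents that add atoms: none
Why: The enzyme binds 8 and NADPH in a ternary complex and transfers the hydride of the dihydronicotinamide to C13 while the active-site acid protonates O13; the oxidised cofactor is returned to NADPH by the same enzyme oxidising isopropanol. The closest known reaction type is the ketoreductase reduction of unbranched dialkyl ketones and of long-chain oxo fatty acids, which follows Prelog's rule. No ring is closed. The new stereocentre C13 is controlled by the two binding pockets alone: the closed small pocket can hold the C14–C16 propyl group but not an eleven-carbon chain, so the C12→C2 chain must lie in the open large pocket with the triphenol head towards solvent, which exposes the re face of C13=O to the hydride and gives the S alcohol. Two selectivities are needed. Facial selectivity rests on the difference in length of the two arms (three atoms against more than eleven), which a pocket of fixed depth can read although the first three atoms of both arms are identical. Site selectivity between C13=O and C1=O rests on the substrate: C1=O is flanked by two ortho hydroxyls, is internally hydrogen-bonded and is partly ionised as a vinylogous acid at pH 7, so it is a poor electrophile and a poor fit for the active site. The product cannot epimerise, and the excess of isopropanol drives the equilibrium to the alcohol.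

## Compound list

1 | cyclododecanone | O=C1CCCCCCCCCCC1 | starting material
2 | butanoyl chloride | CCCC(Cl)=O | starting material
3 | 2-butanoylcyclododecan-1-one (racemic, stereolabile at ring C2) | CCCC(=O)C1CCCCCCCCCCC1=O | intermediate
4 | sodium 13-oxohexadecanoate | CCCC(=O)CCCCCCCCCCCC(=O)[O-].[Na+] | intermediate (not isolated)
5 | 13-oxohexadecanoic acid | CCCC(=O)CCCCCCCCCCCC(O)=O | intermediate
6 | 13-oxohexadecanoyl chloride | CCCC(=O)CCCCCCCCCCCC(Cl)=O | intermediate
7 | benzene-1,3,5-triol (phloroglucinol) | Oc1cc(O)cc(O)c1 | starting material
8 | 1-(2,4,6-trihydroxyphenyl)hexadecane-1,13-dione | CCCC(=O)CCCCCCCCCCCC(=O)c1c(O)cc(O)cc1O | intermediate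
9 | (S)-13-hydroxy-1-(2,4,6-trihydroxyphenyl)hexadecan-1-one | CCC[C@H](O)CCCCCCCCCCCC(=O)c1c(O)cc(O)cc1O | target

## Step count and risk

Total step count: 5. Longest linear sequence: 5 steps (1 → 3 → 5 → 6 → 8 → 9).

**Step 5 (key step).** The most likely failure is insufficient facial discrimination. If the small pocket of the available enzymes cannot seat an n-propyl group, binding becomes ambiguous or turnover stalls. A second failure is aggregation of the amphiphilic substrate in buffer, which would limit conversion. The fallback fixes C13 by C–C bond formation from the chiral pool and not by reduction. It sets out from 7 and comes back to the route at 9. 11-Bromoundec-1-ene would be converted with magnesium into undec-10-en-1-ylmagnesium bromide F1. This would open commercial (S)-2-propyloxirane at its CH2 under CuI catalysis to give (S)-hexadec-15-en-4-ol F2. Acetylation with Ac2O and pyridine would give (S)-hexadec-15-en-4-yl acetate F3. Hydroboration with 9-BBN and oxidation with sodium perborate would give (S)-16-hydroxyhexadecan-4-yl acetate F4. TEMPO/NaOCl/NaClO2 oxidation would give (S)-13-acetoxyhexadecanoic acid F5, and oxalyl chloride would give (S)-13-acetoxyhexadecanoyl chloride F6. AlCl3-mediated acylation of 7 would give (S)-16-oxo-16-(2,4,6-trihydroxyphenyl)hexadecan-4-yl acetate F7. Methanolysis with K2CO3 in MeOH under argon would then give 9. The sequence F1 → F2 → F3 → F4 → F5 → F6 → F7 → 9 is longer than the main route, but it takes the stereocentre from the chiral pool and never puts it at risk.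

**Step 4.** The most likely failure is competing reaction of the Lewis-acid-activated C13 ketone with the very nucleophilic triphenol (hydroxyalkylation and condensation). Over-acylation and incomplete O→C acyl transfer would add to the problem and make purification of the polar product difficult. The fallback removes the free ketone from the acylation by moving the enzymatic reduction forward. It sets out from 5 and comes back at 9. The ketoreductase of step 5 would be applied to 5, an oxo fatty acid, to give (S)-13-hydroxyhexadecanoic acid F8. Acetylation would give (S)-13-acetoxyhexadecanoic acid F5, and the sequence through the acid chloride F6 and the aryl ketone acetate F7 described under step 5 would lead to 9. In the sequence F8 → F5 → F6 → F7 → 9 the free C13 ketone never meets the Lewis acid.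

**Step 2.** The most likely failure is cleavage on the wrong side of the β-diketone. Attack of hydroxide at the exocyclic butanoyl carbonyl is not clearly disfavoured for a twelve-membered ring, whose own carbonyl is hindered, and this deacylation would return 1. The fallback builds the 1,13-keto acid by acyl cross-coupling and not by ring opening. It sets out from 2 and comes back at 5. Methyl 12-bromododecanoate would be converted with zinc and catalytic I2 in DMA into (12-methoxy-12-oxododecyl)zinc bromide F9. Palladium-catalysed Negishi acylation with 2 would give methyl 13-oxohexadecanoate F10, and saponification with LiOH in THF/H2O would give 5. The pair F9 and F10 fixes the position of the ketone by the coupling itself, so no regiochemical question arises.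

**Step 1.** The most likely failure is slow enolisation of the twelve-membered ketone. The acid chloride would then be consumed by ketene formation with the amine base, or by O-acylation. The fallback is a Stork enamine acylation. It sets out from 1 and comes back at 3. Condensation of 1 with morpholine under TsOH catalysis in toluene with removal of water would give 4-(cyclododec-1-en-1-yl)morpholine F11. Acylation with 2 in CHCl3 with Et3N would give 1-[2-(morpholin-4-yl)cyclododec-1-en-1-yl]butan-1-one F12, and hydrolysis with aqueous HCl would give 3. The enamine F11 is a preformed carbon nucleophile, and its acylation product F12 cannot be acylated a second time.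

## Further compounds

F1 | step 5 | undec-10-en-1-ylmagnesium bromide | C=CCCCCCCCCC[Mg]Br
F2 | step 5 | (S)-hexadec-15-en-4-ol | CCC[C@H](O)CCCCCCCCCCC=C
F3 | step 5 | (S)-hexadec-15-en-4-yl acetate | CCC[C@H](OC(C)=O)CCCCCCCCCCC=C
F4 | step 5 | (S)-16-hydroxyhexadecan-4-yl acetate | CCC[C@H](OC(C)=O)CCCCCCCCCCCCO
F5 | step 5 | (S)-13-acetoxyhexadecanoic acid | CCC[C@H](OC(C)=O)CCCCCCCCCCCC(O)=O
F6 | step 5 | (S)-13-acetoxyhexadecanoyl chloride | CCC[C@H](OC(C)=O)CCCCCCCCCCCC(Cl)=O
F7 | step 5 | (S)-16-oxo-16-(2,4,6-trihydroxyphenyl)hexadecan-4-yl acetate | CCC[C@H](OC(C)=O)CCCCCCCCCCCC(=O)c1c(O)cc(O)cc1O
F8 | step 4 | (S)-13-hydroxyhexadecanoic acid | CCC[C@H](O)CCCCCCCCCCCC(O)=O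
F9 | step 2 | (12-methoxy-12-oxododecyl)zinc bromide | COC(=O)CCCCCCCCCCC[Zn]Br
F10 | step 2 | methyl 13-oxohexadecanoate | CCCC(=O)CCCCCCCCCCCC(=O)OC
F11 | step 1 | 4-(cyclododec-1-en-1-yl)morpholine | C1(N2CCOCC2)=CCCCCCCCCCC1
F12 | step 1 | 1-[2-(morpholin-4-yl)cyclododec-1-en-1-yl]butan-1-one | CCCC(=O)C1=C(N2CCOCC2)CCCCCCCCCC1
A1 | alternative 1 | (S)-2-propyloxirane | CCC[C@H]1CO1
A2 | alternative 1 | undec-10-en-1-ylmagnesium bromide | C=CCCCCCCCCC[Mg]Br
A3 | alternative 1 | (S)-hexadec-15-en-4-ol | CCC[C@H](O)CCCCCCCCCCC=C
A4 | alternative 1 | (S)-13-acetoxyhexadecanoic acid | CCC[C@H](OC(C)=O)CCCCCCCCCCCC(O)=O
A5 | alternative 2 | rac-2-(1-chlorobutyl)-4,4,5,5-tetramethyl-1,3,2-dioxaborolane | CCCC(Cl)B1OC(C)(C)C(C)(C)O1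
A6 | alternative 2 | (12-methoxy-12-oxododecyl)zinc bromide | COC(=O)CCCCCCCCCCC[Zn]Br
A7 | alternative 2 | methyl (S)-13-(4,4,5,5-tetramethyl-1,3,2-dioxaborolan-2-yl)hexadecanoate | CCC[C@H](B1OC(C)(C)C(C)(C)O1)CCCCCCCCCCCC(=O)OC
A8 | alternative 3 | 1-(2,4,6-trihydroxyphenyl)hexadecan-1-one | CCCCCCCCCCCCCCCC(=O)c1c(O)cc(O)cc1O
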